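Ring B is numbered as a cyclohexa-2,5-dienone (C1 C=O, C2 bears the CH2 bridge, C3 C–OH, C4 quaternary, C5 C–OH, C6 bears butanoyl). Everything rests on the C3–C4 disconnection. The chain C3–C2–C1–C6–C5–C4 is that of a 4-hydroxy-2-pyranone, C3 being the lactone C=O and C4 the CH of a 6-sec-alkyl group. Double deprotonation should open the lactone to a dienylketene bis-enolate that recloses through carbon, giving carbocycle and quaternary stereocentre in one operation. The precursor is a flat triacetic acid lactone derivative. Its chiral 3-aminomethyl arm differentiates the ring flanks, biases the closure and later leaves to make the methylene bridge.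

Key step: step 4

Assumption: the sense of induction by the amine 7 cannot be derived from precedent; both enantiomers are commercially available, and the route is written for the one that favours the depicted quaternary centre of 12.

Step 1
Reactants: 1 4-hydroxy-6-methyl-2H-pyran-2-one (triacetic acid lactone); 2 1-bromo-3-methylbut-2-ene (prenyl bromide)
Product: 4 4-hydroxy-6-(4-methylpent-3-en-1-yl)-2H-pyran-2-one, via dilithiated lactone 3 (not isolated)
Conditions: LiN(iPr)2 (2.3 equiv), THF–DMPU, −78 to −20 °C; 2, −78 °C to rt; aq. HCl
Reagents that add atoms: none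
Why: Dianion alkylation (SN2): the doubly deprotonated 4-hydroxy-2-pyranone reacts with the allylic bromide at its last-formed and most basic site, the exocyclic 6-CH2 carbon, and no stereocentre is formed.

Step 2
Reactants: 4 4-hydroxy-6-(4-methylpent-3-en-1-yl)-2H-pyran-2-one
Product: 6 (±)-4-hydroxy-6-(5-methylhex-4-en-2-yl)-2H-pyran-2-one, via dilithiated pyranone 5 (not isolated)
Conditions: LiN(iPr)2 (2.3 equiv), THF–DMPU, −78 to −20 °C; MeI, −78 °C to rt; aq. HCl
Reagents that add atoms: iodomethane, CI
Why: Second dianion alkylation (SN2) at the same, now secondary, side-chain carbon; the new stereocentre forms racemic, which is harmless because step 4 planarises it.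

Step 3
Reactants: 6 (±)-4-hydroxy-6-(5-methylhex-4-en-2-yl)-2H-pyran-2-one; 7 2-(methoxymethyl)pyrrolidine (the enantiomer that delivers (4S)-12 in step 4)
Product: 9 4-hydroxy-3-{[2-(methoxymethyl)pyrrolidin-1-yl]methyl}-6-(5-methylhex-4-en-2-yl)-2H-pyran-2-one (both epimers at the side-chain carbon), via N-hydroxymethyl amine 8 (not isolated)
Conditions: aq. CH2O + 7, EtOH, 0 °C; then 6, 0 °C to rt
Reagents that add atoms: formaldehyde, C=O
Why: Mannich reaction: the preformed hemiaminal 8 delivers the iminium ion to C3 of the pyranone, its only strongly nucleophilic carbon, premixing amine and formaldehyde should suppress methylene-bis-pyranone formation, and the pyrrolidine stereocentre is untouched.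

Step 4
Reactants: 9 4-hydroxy-3-{[2-(methoxymethyl)pyrrolidin-1-yl]methyl}-6-(5-methylhex-4-en-2-yl)-2H-pyran-2-one
Product: 12 (4S)-3,5-dihydroxy-2-{[2-(methoxymethyl)pyrrolidin-1-yl]methyl}-4-methyl-4-(3-methylbut-2-en-1-yl)cyclohexa-2,5-dien-1-one, via dilithiated pyranone 10 (not isolated), via dienylketene bis-enolate 11 (not isolated)
Conditions: lithium 2,2,6,6-tetramethylpiperidide (2.5 equiv), THF, high dilution, −78 to 50 °C; AcOH quench; chromatography
Reagents that add atoms: none
Why: Proposed new method: two equivalents of base give dianion 10, whose lactone enolate should expel the ring oxygen as an enolate (E1cB, as aryl-ester enolates do) to give dienylketene 11 with both chain ends cis on the central C=C as inherited from the ring, and the C(Me)(prenyl) enolate carbon then adds to the ketene carbon. The closest known reactions are the thermal reclosure of dienylketenes to cyclohexa-2,4-dienones (last event of the Danheiser annulation, reverse of the Barton–Quinkert opening) and the base-induced Claisen recyclisation of 6-(2-oxoalkyl)-4-hydroxy-2-pyranones to acylphloroglucinols. The six-membered carbocycle closes in a 6-(enolendo)-exo-dig mode, equally a 6π electrocyclisation of an oxido-substituted dienylketene. The new quaternary centre is controlled by the pyrrolidine arm: its N and OMe hold the lithium that binds the developing oxygen at the ketene carbon, one face beside the new bond is covered, the longer prenyl group should turn to the open face whichever enolate geometry reacts, and the minor epimer is a diastereomer that chromatography removes. The step needs C- over O-acylation, which the substrate secures because O-attack only regenerates 10 while C-attack ends in a far less basic triketone dianion, and every other internal nucleophile would give a four-membered ring. The aminomethyl group keeps the two flanks of the new ring different, so enol tautomerism cannot racemise 12.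

Step 5
Reactants: 12 (4S)-3,5-dihydroxy-2-{[2-(methoxymethyl)pyrrolidin-1-yl]methyl}-4-methyl-4-(3-methylbut-2-en-1-yl)cyclohexa-2,5-dien-1-one
Product: 14 (4R)-6-butanoyl-3,5-dihydroxy-2-{[2-(methoxymethyl)pyrrolidin-1-yl]methyl}-4-methyl-4-(3-methylbut-2-en-1-yl)cyclohexa-2,5-dien-1-one, via enol butanoate 13 (not isolated)
Conditions: PrCOCl (1.1 equiv), Et3N, CH2Cl2, 0 °C; then DMAP (cat.), rt
Reagents that add atoms: butanoyl chloride, CCCC(=O)Cl
Why: O-acylation followed by DMAP-mediated O-to-C acyl migration (Fries-type rearrangement of 1,3-dione enol esters): C6 is the only ring carbon still bearing hydrogen, the hydrogen-bonded triketone is the thermodynamic sink, and the quaternary centre is not involved (its descriptor changes only through the CIP ranking).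

Step 6
Reactants: 15 benzene-1,3,5-triol (phloroglucinol); 16 hexanoyl chloride
Product: 17 1-(2,4,6-trihydroxyphenyl)hexan-1-one
Conditions: AlCl3 (3 equiv), CH2Cl2–PhNO2, 0 to 40 °C; aq. HCl
Reagents that add atoms: none
Why: Friedel–Crafts acylation of the symmetric, very electron-rich arene should stop after one acyl group because the product ketone is deactivated and chelated to aluminium.

Step 7
Reactants: 17 1-(2,4,6-trihydroxyphenyl)hexan-1-one
Product: 18 1-(2,6-dihydroxy-4-methoxyphenyl)hexan-1-one
Conditions: MeI (1 equiv), K2CO3 (1 equiv), acetone, rt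
Reagents that add atoms: iodomethane, CI
Why: Williamson ether synthesis: the 4-OH para to the ketone is the most acidic hydroxyl and the only one not held in a hydrogen bond to the carbonyl group, so one equivalent of base and MeI should alkylate it selectively.

Step 8
Reactants: 14 (4R)-6-butanoyl-3,5-dihydroxy-2-{[2-(methoxymethyl)pyrrolidin-1-yl]methyl}-4-methyl-4-(3-methylbut-2-en-1-yl)cyclohexa-2,5-dien-1-one; 18 1-(2,6-dihydroxy-4-methoxyphenyl)hexan-1-one
Product: 20 Elaphopilosin B, via exocyclic enone 19 (not isolated)
Conditions: 18 (2 equiv), toluene, 90 °C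
Reagents that add atoms: none
Why: Mannich-base coupling: thermal retro-Michael loss of the amine gives exocyclic enone 19, which one of the two equivalent free aromatic CH positions of 18 attacks in a Friedel–Crafts-type Michael addition, and the quaternary centre is a spectator.

Compound list
1 | 4-hydroxy-6-methyl-2H-pyran-2-one (triacetic acid lactone) | CC1=CC(O)=CC(=O)O1 | starting material
2 | 1-bromo-3-methylbut-2-ene (prenyl bromide) | CC(C)=CCBr | starting material
3 | dilithiated lactone (dianion of 1, exocyclic methylene bis-enolate) | C=C1C=C([O-])C=C([O-])O1.[Li+].[Li+] | intermediate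
4 | 4-hydroxy-6-(4-methylpent-3-en-1-yl)-2H-pyran-2-one | CC(C)=CCCC1=CC(O)=CC(=O)O1 | intermediate
5 | dilithiated pyranone (dianion of 4) | CC(C)=CCC=C1C=C([O-])C=C([O-])O1.[Li+].[Li+] | intermediate
6 | (±)-4-hydroxy-6-(5-methylhex-4-en-2-yl)-2H-pyran-2-one | CC(C)=CCC(C)C1=CC(O)=CC(=O)O1 | intermediate
7 | 2-(methoxymethyl)pyrrolidine (one enantiomer, drawn without its configuration here and in 8–14, F3 and F4) | COCC1CCCN1 | starting material
8 | [2-(methoxymethyl)pyrrolidin-1-yl]methanol (hemiaminal) | COCC1CCCN1CO | intermediate
9 | 4-hydroxy-3-{[2-(methoxymethyl)pyrrolidin-1-yl]methyl}-6-(5-methylhex-4-en-2-yl)-2H-pyran-2-one, both side-chain epimers | COCC1CCCN1CC2=C(O)C=C(OC2=O)C(C)CC=C(C)C | intermediate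
10 | dilithiated pyranone (dianion of 9, exocyclic tetrasubstituted alkylidene) | COCC1CCCN1CC2=C([O-])OC(=C(C)CC=C(C)C)C=C2[O-].[Li+].[Li+] | intermediate
11 | dienylketene bis-enolate (ring-opened 10, chain ends cis on the central C=C) | COCC1CCCN1CC(=C=O)/C([O-])=C\C([O-])=C(C)CC=C(C)C.[Li+].[Li+] | intermediate
12 | (4S)-3,5-dihydroxy-2-{[2-(methoxymethyl)pyrrolidin-1-yl]methyl}-4-methyl-4-(3-methylbut-2-en-1-yl)cyclohexa-2,5-dien-1-one | COCC1CCCN1CC2=C(O)[C@@](C)(CC=C(C)C)C(O)=CC2=O | intermediate
13 | enol butanoate of 12 (butanoyl on the oxygen of ring-B C1, quaternary centre unchanged) | COCC1CCCN1CC2=C(O)[C@@](C)(CC=C(C)C)C(=O)C=C2OC(=O)CCC | intermediate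
14 | (4R)-6-butanoyl-3,5-dihydroxy-2-{[2-(methoxymethyl)pyrrolidin-1-yl]methyl}-4-methyl-4-(3-methylbut-2-en-1-yl)cyclohexa-2,5-dien-1-one (same spatial arrangement as 12) | COCC1CCCN1CC2=C(O)[C@@](C)(CC=C(C)C)C(O)=C(C(=O)CCC)C2=O | intermediate
15 | benzene-1,3,5-triol (phloroglucinol) | Oc1cc(O)cc(O)c1 | starting material
16 | hexanoyl chloride | CCCCCC(=O)Cl | starting material
17 | 1-(2,4,6-trihydroxyphenyl)hexan-1-one | CCCCCC(=O)c1c(O)cc(O)cc1O | intermediate
18 | 1-(2,6-dihydroxy-4-methoxyphenyl)hexan-1-one | CCCCCC(=O)c1c(O)cc(OC)cc1O | intermediate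
19 | (4S)-2-butanoyl-3-hydroxy-4-methyl-6-methylidene-4-(3-methylbut-2-en-1-yl)cyclohex-2-ene-1,5-dione (same spatial arrangement as 14) | C=C1C(=O)[C@@](C)(CC=C(C)C)C(O)=C(C(=O)CCC)C1=O | intermediate
20 | Elaphopilosin B, (4R)-6-butanoyl-2-[(3-hexanoyl-2,4-dihydroxy-6-methoxyphenyl)methyl]-3,5-dihydroxy-4-methyl-4-(3-methylbut-2-en-1-yl)cyclohexa-2,5-dien-1-one | CCCCCC(=O)c1c(O)cc(OC)c(CC2=C(O)[C@@](C)(CC=C(C)C)C(O)=C(C(=O)CCC)C2=O)c1O | target

Total step count: 8. Longest linear sequence: 6 (steps 1, 2, 3, 4, 5, 8).

Steps most likely to fail

Risk 1 (step 4). The hindered tertiary C–H may resist removal. The dianion may stay closed or add to a second pyranone instead of opening. Facial selectivity of the closure may be poor. The fallback uses known chemistry and closes the same bond, and it sets out from 6. Methanolysis with Mg(OMe)2 in MeOH should open the lactone to methyl 6,9-dimethyl-3,5-dioxodec-8-enoate F1. A Dieckmann cyclisation promoted by Me2AlSEt (thioester formation, aluminium enolate) should close it onto the tertiary carbon. This gives achiral 3,5-dihydroxy-4-methyl-4-(3-methylbut-2-en-1-yl)cyclohexa-2,5-dien-1-one F2. A Mannich reaction of F2 with hemiaminal 8 then gives 12 beside the ring epimer of 12 F3. The two are diastereomers and are separated, and the route is rejoined at 12. In this variant the configuration comes from the separation alone.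

Risk 2 (step 8). The liberated amine may add back. The exocyclic enone may oligomerise faster than the arene attacks. The arene may also be alkylated twice. The fallback sets out from 14. N-methylation with MeI gives the N-methylammonium iodide of 14 F4, whose leaving group departs far below the temperature of step 8. With NaHCO3 in MeCN at 0 to 20 °C, in the presence of excess 18, enone 19 should be released slowly and captured at once. The route is rejoined at 20.

Risk 3 (step 5). The acyl group may stay on oxygen. Base and DMAP may also trigger premature loss of the aminomethyl arm. The fallback sets out from 12 and inverts the order of the last two bond formations. Compound 12 is first heated with 18, as in step 8, to give the des-butanoyl dimer F5. The butanoyl group is then placed on the only free ring-B carbon with butanoic acid, DCC and DMAP (one-pot O-acylation and acyl migration). Any phenol ester is cleaved with K2CO3 in MeOH, and the route is rejoined at 20.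

Further compounds
F1 | step 4 | methyl 6,9-dimethyl-3,5-dioxodec-8-enoate | COC(=O)CC(=O)CC(=O)C(C)CC=C(C)C
F2 | step 4 | 3,5-dihydroxy-4-methyl-4-(3-methylbut-2-en-1-yl)cyclohexa-2,5-dien-1-one (achiral) | CC(C)=CCC1(C)C(O)=CC(=O)C=C1O
F3 | step 4 | ring epimer of 12, (4R)-3,5-dihydroxy-2-{[2-(methoxymethyl)pyrrolidin-1-yl]methyl}-4-methyl-4-(3-methylbut-2-en-1-yl)cyclohexa-2,5-dien-1-one | COCC1CCCN1CC2=C(O)[C@](C)(CC=C(C)C)C(O)=CC2=O
F4 | step 8 | N-methylammonium iodide of 14 | COCC1CCC[N+]1(C)CC2=C(O)[C@@](C)(CC=C(C)C)C(O)=C(C(=O)CCC)C2=O.[I-]
F5 | step 5 | des-butanoyl dimer, 2-[(3-hexanoyl-2,4-dihydroxy-6-methoxyphenyl)methyl]-3,5-dihydroxy-4-methyl-4-(3-methylbut-2-en-1-yl)cyclohexa-2,5-dien-1-one, quaternary centre as in 12 | CCCCCC(=O)c1c(O)cc(OC)c(CC2=C(O)[C@@](C)(CC=C(C)C)C(O)=CC2=O)c1O
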